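The readings are calculated for an exercise; scatter was added.

The partner is the budget in flasks blue and amber, which share one charge and differ in temperature.

| flask | substrate | partner | temperature | remark | time |
|---|---|---|---|---|---|
| ash | 0.25 M | 0.34 M | 30 °C | run made earlier |  |
| maple | 0.25 M | 0.75 M | 50 °C | run made earlier |  |
| cedar | 0.12 M | 0.50 M | 30 °C | run made earlier |  |
| blue | 0.25 M | 0.500 M | 35 °C |  | 10 d |
| amber | 0.25 M | 0.500 M | 65 °C |  | 10 d |

| run | time / d | first product / % | substrate / % |
|---|---|---|---|
| ash | 0.833 | 17 | 83 |
| ash | 1.25 | 25 | 82 |
| ash | 1.67 | 27 | 74 |
| ash | 3.00 | 37 | 60 |
| ash | 4.00 | 41 | 51 |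
| ash | 6.00 | 47 | 41 |
| ash | 10.0 | 53 | 31 |
| maple | 0.250 | 46 | 45 |
| maple | 0.833 | 55 | 12 |
| maple | 1.25 | 43 | 3 |
| maple | 2.08 | 38 | 0 |
| maple | 3.00 | 28 | 4 |
| maple | 4.00 | 18 | 1 |
| maple | 5.00 | 18 | 0 |
| cedar | 0.833 | 20 | 74 |
| cedar | 2.50 | 43 | 45 |
| cedar | 5.00 | 51 | 26 |
| cedar | 8.00 | 53 | 12 |
| cedar | 10.0 | 49 | 8 |

(readings scatter by 2 percentage points)

- the numbers in the tables scatter by 2 percentage points (one standard deviation)
- candidate steps: substrate + partner -> first product; partner + first product -> bis adduct; partner + bis adduct -> triple product; substrate -> decomposition product

1. the flask with the highest amount of first product, in percent of the substrate charged ("all alike" if they lie within 1.5 percentage points) (blue / amber / all alike)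
2. final first product, as a percentage of the substrate charged, in blue
3. final first product, as a percentage of the substrate charged, in amber

1. Each substrate takes one partner to reach first product, two to reach bis adduct and 3 to reach triple product. Blue and amber hold 2.00 partners per substrate. If partner (the limiting reagent) ran out with the substrate converted and bis adduct empty, first product would hold 3 minus that ratio, halved, which is 50.0% of the charge: the partner-budget share.

2. The second way makes bis adduct the last stop. The same counting then leaves first product at 0%, so the two ways part by the whole share.

3. The maple run can test them. With its first product reading 18% at 4.00 d and its substrate taken as gone, the bis count leaves 39.3% of the partner, more than the 12.0% of the triple count. First product then reads 18% at 5.00 d, flat within the scatter of 2 percentage points. That favours the smaller remainder, though only as a lean, so the bis count is the one set aside.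

4. Amber is hotter than maple, and maple's substrate already read 3% at 1.25 d, so amber should reach the end of its count and finish under the share. Blue is cooler than amber. The share does not carry over to the ash and cedar runs, whose charges differ from blue's, but they stood near blue's temperature and at 10.0 d read 53% and 49% of first product, with 31% and 8% of substrate still there, so blue should still be under way at its end, with first product near those readings, and should be the richer flask.

The forecast gives blue as richest, with 48% in blue and 12% in amber, where first product “decays second order with the remaining partner”, which parts from this reckoning on amber.

    substrate + partner → first product (k = 0.0460 /M/h, Ea = 85.0 kJ/mol)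
    partner + first product → bis adduct (k = 0.0190 /M/h, Ea = 79.0 kJ/mol)
    partner + bis adduct → triple product (k = 0.160 /M/h, Ea = 69.0 kJ/mol)
    substrate → decomposition product (k = 2.00 × 10⁻⁵ /h, Ea = 125 kJ/mol)
    (constants at 35 °C)

Blue ends richer, with 48.5% of first product against 41.0% in amber, and at 10.0 d blue still holds 16% of its partner while first product is used up faster than it is made. In amber the steps ran while partner lasted: by 5.00 d partner was down to 0.00840%, and first product has stood at 41.0% since, under the share of 50.0%, with 7.74% in bis adduct. Blue's neighbour charged with 0.10 M of substrate counts to a negative share, −100%, and keeps 54% of its partner, with 30.6% of first product.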